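**Plan**
- Retrosynthetic cuts: the C15 acetate and the free C19 acid are unmasked last. Ring B is cut at C8–C9, then the chain at C9=C11, then C8≡C17, and finally ring C of a podocarpate is excised.
- Enabling feature: ring B carries the exocyclic C8=C17 methylene directly beside C9, which bears the C11 side chain. This is the imprint of a terminal C8≡C17 alkyne that has added across a C9=C11 alkene on ring A.
- Forward order: ring A is bought intact, ring C is degraded to C8 and C9 carboxyl arms, the C11–C16 chain is joined at C9 by olefination, C8 is homologated to the alkyne, and ring B closes in the key step.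
- Stereochemistry: C4, C5 and C10 come from (+)-podocarpic acid. C13 comes from (R)-methyl hydrogen 3-methylglutarate. C9 is set by substrate control in the ring closure.

Key step: step 14

Remark: podocarpane/labdane numbering is used for all intermediates. The side chain needs only five chain carbons (C11–C15) plus C16, so the commercial (R)-monoester of 3-methylglutaric acid is used as the C13 source.

**Step 1**
Reactants: 1 (+)-podocarpic acid
Product: 2 methyl O-methylpodocarpate (methyl 12-methoxypodocarpa-8,11,13-trien-19-oate)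
Conditions: MeI (3 equiv), K2CO3, DMF, 25 °C
Reagents that add atoms: iodomethane, CI
Why: Williamson etherification of the phenol and SN2 O-alkylation of the carboxylate proceed together, because attack at the methyl carbon is indifferent to the shielding of the axial C4 carboxyl.

**Step 2**
Reactants: 2 methyl O-methylpodocarpate
Product: 3 (1S,2R,3S)-2-(2-carboxyethyl)-3-(methoxycarbonyl)-1,3-dimethylcyclohexane-1-carboxylic acid (ring A with C8 and C9 as CO2H)
Conditions: O3, CH2Cl2–MeOH, −40 °C to 0 °C; then 30% H2O2, HCO2H, 25→45 °C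
Reagents that add atoms: ozone, [O-][O+]=O; hydrogen peroxide, OO
Why: Exhaustive ozonolysis of the electron-rich anisole ring with oxidative (performic acid) work-up should cleave every C=C bond of ring C, leaving only C8 and C9 as carboxylic acids and the C4, C5 and C10 centres untouched.

**Step 3**
Reactants: 3 seco-diacid
Product: 4 (1S,2R,3S)-3-(methoxycarbonyl)-2-(3-methoxy-3-oxopropyl)-1,3-dimethylcyclohexane-1-carboxylic acid (C8 methyl ester, C9 acid)
Conditions: MeOH, H2SO4 (cat.), 25 °C
Reagents that add atoms: methanol, CO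
Why: Fischer esterification should discriminate sterically, since the primary C8 acid esterifies readily whereas the tertiary C9 acid on quaternary C10 forms its tetrahedral intermediate far too slowly.

**Step 4**
Reactants: 4 C9 acid diester
Product: 5 methyl (1S,2R,3S)-3-(hydroxymethyl)-2-(3-methoxy-3-oxopropyl)-1,3-dimethylcyclohexane-1-carboxylate (C9 alcohol)
Conditions: BH3·SMe2, THF, 0→25 °C; MeOH quench
Reagents that add atoms: none
Why: Chemoselective borane reduction takes the free acid through its acyloxyborane to the neopentyl alcohol much faster than it attacks either methyl ester.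

**Step 5**
Reactants: 5 C9 alcohol diester
Product: 6 methyl (1S,2R,3S)-3-formyl-2-(3-methoxy-3-oxopropyl)-1,3-dimethylcyclohexane-1-carboxylate (C9 aldehyde)
Conditions: Dess–Martin periodinane, CH2Cl2, 25 °C
Reagents that add atoms: none
Why: Dess–Martin oxidation converts hindered primary alcohols to aldehydes under neutral conditions, and the product is non-enolisable at C10.

**Step 6**
Reactants: 7 (R)-methyl hydrogen 3-methylglutarate
Product: 8 methyl (3R)-5-hydroxy-3-methylpentanoate
Conditions: BH3·SMe2, THF, −10→25 °C; MeOH quench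
Reagents that add atoms: none
Why: Chemoselective borane reduction of the acid in the presence of the ester differentiates the two arms, and the stereocentre is β to both carbonyls and cannot epimerise.

**Step 7**
Reactants: 8 methyl (3R)-5-hydroxy-3-methylpentanoate
Product: 9 methyl (3R)-5-[(tert-butyldimethylsilyl)oxy]-3-methylpentanoate
Conditions: TBSCl, imidazole, DMF, 0→25 °C (crude 8 used at once)
Reagents that add atoms: tert-butyldimethylsilyl chloride, CC(C)(C)[Si](C)(C)Cl
Why: Imidazole-promoted silylation of the primary alcohol is fast and should pre-empt lactonisation of the hydroxy ester.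

**Step 8**
Reactants: 9 silyloxy ester
Product: 10 (3S)-5-[(tert-butyldimethylsilyl)oxy]-3-methylpentan-1-ol
Conditions: DIBAL-H (2.5 equiv), CH2Cl2, −78→0 °C; Rochelle salt
Reagents that add atoms: none
Why: DIBAL reduction of an ester to the primary alcohol leaves the silyl ether intact; the descriptor changes from R to S only because the priorities of the two arms are exchanged.

**Step 9**
Reactants: 10 (3S)-5-(TBSO)-3-methylpentan-1-ol
Product: 11 5-{[(3R)-5-(tert-butyldimethylsilyloxy)-3-methylpentyl]sulfanyl}-1-phenyl-1H-tetrazole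
Conditions: 1-phenyl-1H-tetrazole-5-thiol, PPh3, DIAD, THF, 0→25 °C
Reagents that add atoms: 1-phenyl-1H-tetrazole-5-thiol, Sc1nnnn1-c1ccccc1
Why: Mitsunobu thioetherification works well with this acidic thiol and an unhindered primary alcohol, and it does not touch the remote stereocentre.

**Step 10**
Reactants: 11 tetrazolyl sulfide
Product: 12 5-{[(3R)-5-(tert-butyldimethylsilyloxy)-3-methylpentyl]sulfonyl}-1-phenyl-1H-tetrazole
Conditions: (NH4)6Mo7O24·4H2O (cat.), 30% H2O2, EtOH, 0→25 °C
Reagents that add atoms: hydrogen peroxide, OO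
Why: Molybdate-catalysed peroxide oxidation is the standard sulfide-to-sulfone conversion for Julia–Kocienski reagents and tolerates a primary TBS ether.

**Step 11**
Reactants: 6 C9 aldehyde diester; 12 tetrazolyl sulfone
Product: 13 methyl (1S,2R,3R)-3-[(1E,4S)-6-(tert-butyldimethylsilyloxy)-4-methylhex-1-en-1-yl]-2-(3-methoxy-3-oxopropyl)-1,3-dimethylcyclohexane-1-carboxylate (E C9=C11 alkene)
Conditions: 12, KHMDS, DME, −60 °C; then 6, −60→25 °C; aq. NH4Cl
Reagents that add atoms: none
Why: Julia–Kocienski olefination (addition, Smiles rearrangement, loss of SO2 and tetrazololate) with a potassium counter-ion in DME should favour the E alkene, all the more with an α-quaternary aldehyde, and the premetalated sulfone adds to the aldehyde far faster than to a methyl ester at low temperature.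

**Step 12**
Reactants: 13 E-alkene diester
Product: 14 methyl (1S,2R,3R)-3-[(1E,4S)-6-(tert-butyldimethylsilyloxy)-4-methylhex-1-en-1-yl]-1,3-dimethyl-2-(3-oxopropyl)cyclohexane-1-carboxylate (C8 aldehyde)
Conditions: DIBAL-H (1.1 equiv), CH2Cl2, −78 °C; MeOH, Rochelle salt
Reagents that add atoms: none
Why: Partial DIBAL reduction stops at the aluminium hemiacetal of the unhindered C8 ester at −78 °C, while the axial, neopentyl C19 ester is too shielded to react.

**Step 13**
Reactants: 14 C8 aldehyde
Product: 15 methyl (1S,2R,3R)-2-(but-3-yn-1-yl)-3-[(1E,4S)-6-(tert-butyldimethylsilyloxy)-4-methylhex-1-en-1-yl]-1,3-dimethylcyclohexane-1-carboxylate (1,7-enyne)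
Conditions: dimethyl (1-diazo-2-oxopropyl)phosphonate, K2CO3, MeOH, 0→25 °C
Reagents that add atoms: dimethyl (1-diazo-2-oxopropyl)phosphonate, CC(=O)C(=[N+]=[N-])P(=O)(OC)OC
Why: Ohira–Bestmann (Seyferth–Gilbert) homologation converts the aldehyde into the terminal alkyne, adding C17, under mild carbonate conditions that leave the esters, the silyl ether and the alkene unchanged.

**Step 14**
Reactants: 15 1,7-enyne
Product: 16 methyl (13S)-15-(tert-butyldimethylsilyloxy)labd-8(17)-en-19-oate
Conditions: Pd2(dba)3·CHCl3 (2.5 mol %), P(o-tol)3 (10 mol %), AcOH (1.5 equiv), Et3SiH (5 equiv), PhMe, 25→50 °C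
Reagents that add atoms: none
Why: Pd(0) and acetic acid give H–Pd–OAc, which adds across the terminal C8≡C17 alkyne with hydrogen to C17 and palladium to C8; the C8 vinylpalladium inserts the E C9=C11 alkene syn to form C8–C9 and put palladium on C11, and the silane exchanges acetate for hydride so that C–H reductive elimination at C11 returns Pd(0). The closest known reaction type is the palladium-hydride reductive cyclisation of 1,6- and 1,7-enynes to alkylidenecycloalkanes with silane termination. Ring B closes by 6-exo-trig carbopalladation of C8 onto C9, which the four-centre insertion geometry favours over 7-endo closure. The new C9 centre is set by substrate control: ring A, fixed by C5 and C10 with both arms equatorial, should direct closure through a chair-like trans-decalin transition state with the alkene pseudo-equatorial, so C8 bonds to the face that leaves H9 axial and α, anti to the C10 methyl. The step needs palladium at the internal alkyne carbon, which a terminal alkyne held next to the alkene provides, and hydride capture at C11 faster than β-hydride elimination toward C12, which the excess silane secures. The shielded C19 ester and the silyl ether are spectators, and the 1,1-disubstituted exocyclic alkene formed is a poor acceptor for further Pd–H addition.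

**Step 15**
Reactants: 16 methyl (13S)-15-(TBSO)labd-8(17)-en-19-oate
Product: 17 (13S)-15-(tert-butyldimethylsilyloxy)labd-8(17)-en-19-oic acid
Conditions: n-PrSLi (from n-PrSH, n-BuLi), HMPA, 25 °C; then 1 M HCl
Reagents that add atoms: none
Why: Thiolate SN2 O-alkyl cleavage attacks the ester methyl carbon and is therefore insensitive to the hindrance at the axial C19 carbonyl, and this soft, weakly basic nucleophile should not move the exocyclic alkene or disturb the silyl ether.

**Step 16**
Reactants: 17 silyl ether acid
Product: 18 imbricatolic acid, (13S)-15-hydroxylabd-8(17)-en-19-oic acid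
Conditions: HF·pyridine, pyridine, THF, 0→25 °C
Reagents that add atoms: none
Why: Fluoride-mediated desilylation of a primary TBS ether under pyridine buffering avoids acid-promoted migration of the 8(17) double bond.

**Step 17**
Reactants: 18 imbricatolic acid
Product: 19 target, (13S)-15-acetoxylabd-8(17)-en-19-oic acid
Conditions: Ac2O, pyridine, DMAP (cat.), CH2Cl2, 0→25 °C; aqueous work-up
Reagents that add atoms: acetic anhydride, CC(=O)OC(C)=O
Why: DMAP-catalysed acetylation is selective for the primary C15 alcohol, because the hindered tertiary acid can at most form a mixed anhydride that the aqueous work-up hydrolyses.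

**Compound list**
1 | (+)-podocarpic acid | Oc1ccc2CC[C@@H]3[C@](C)(CCC[C@]3(C)C(=O)O)c2c1 | starting material
2 | methyl O-methylpodocarpate | COc1ccc2CC[C@@H]3[C@](C)(CCC[C@]3(C)C(=O)OC)c2c1 | intermediate
3 | (1S,2R,3S)-2-(2-carboxyethyl)-3-(methoxycarbonyl)-1,3-dimethylcyclohexane-1-carboxylic acid | OC(=O)CC[C@@H]1[C@](C)(CCC[C@]1(C)C(=O)OC)C(=O)O | intermediate
4 | (1S,2R,3S)-3-(methoxycarbonyl)-2-(3-methoxy-3-oxopropyl)-1,3-dimethylcyclohexane-1-carboxylic acid | COC(=O)CC[C@@H]1[C@](C)(CCC[C@]1(C)C(=O)OC)C(=O)O | intermediate
5 | methyl (1S,2R,3S)-3-(hydroxymethyl)-2-(3-methoxy-3-oxopropyl)-1,3-dimethylcyclohexane-1-carboxylate | COC(=O)CC[C@@H]1[C@](C)(CCC[C@]1(C)C(=O)OC)CO | intermediate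
6 | methyl (1S,2R,3S)-3-formyl-2-(3-methoxy-3-oxopropyl)-1,3-dimethylcyclohexane-1-carboxylate | COC(=O)CC[C@@H]1[C@](C)(CCC[C@]1(C)C(=O)OC)C=O | intermediate
7 | (R)-methyl hydrogen 3-methylglutarate, (3R)-5-methoxy-3-methyl-5-oxopentanoic acid | COC(=O)C[C@H](C)CC(=O)O | starting material
8 | methyl (3R)-5-hydroxy-3-methylpentanoate | COC(=O)C[C@H](C)CCO | intermediate
9 | methyl (3R)-5-[(tert-butyldimethylsilyl)oxy]-3-methylpentanoate | COC(=O)C[C@H](C)CCO[Si](C)(C)C(C)(C)C | intermediate
10 | (3S)-5-[(tert-butyldimethylsilyl)oxy]-3-methylpentan-1-ol | OCC[C@H](C)CCO[Si](C)(C)C(C)(C)C | intermediate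
11 | 5-{[(3R)-5-(tert-butyldimethylsilyloxy)-3-methylpentyl]sulfanyl}-1-phenyl-1H-tetrazole | c1ccccc1-n1nnnc1SCC[C@H](C)CCO[Si](C)(C)C(C)(C)C | intermediate
12 | 5-{[(3R)-5-(tert-butyldimethylsilyloxy)-3-methylpentyl]sulfonyl}-1-phenyl-1H-tetrazole | c1ccccc1-n1nnnc1S(=O)(=O)CC[C@H](C)CCO[Si](C)(C)C(C)(C)C | intermediate
13 | methyl (1S,2R,3R)-3-[(1E,4S)-6-(tert-butyldimethylsilyloxy)-4-methylhex-1-en-1-yl]-2-(3-methoxy-3-oxopropyl)-1,3-dimethylcyclohexane-1-carboxylate | COC(=O)CC[C@@H]1[C@](C)(CCC[C@]1(C)C(=O)OC)/C=C/C[C@H](C)CCO[Si](C)(C)C(C)(C)C | intermediate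
14 | methyl (1S,2R,3R)-3-[(1E,4S)-6-(tert-butyldimethylsilyloxy)-4-methylhex-1-en-1-yl]-1,3-dimethyl-2-(3-oxopropyl)cyclohexane-1-carboxylate | O=CCC[C@@H]1[C@](C)(CCC[C@]1(C)C(=O)OC)/C=C/C[C@H](C)CCO[Si](C)(C)C(C)(C)C | intermediate
15 | methyl (1S,2R,3R)-2-(but-3-yn-1-yl)-3-[(1E,4S)-6-(tert-butyldimethylsilyloxy)-4-methylhex-1-en-1-yl]-1,3-dimethylcyclohexane-1-carboxylate | C#CCC[C@@H]1[C@](C)(CCC[C@]1(C)C(=O)OC)/C=C/C[C@H](C)CCO[Si](C)(C)C(C)(C)C | intermediate
16 | methyl (13S)-15-(tert-butyldimethylsilyloxy)labd-8(17)-en-19-oate | C=C1CC[C@@H]2[C@](C)(CCC[C@]2(C)C(=O)OC)[C@H]1CC[C@H](C)CCO[Si](C)(C)C(C)(C)C | intermediate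
17 | (13S)-15-(tert-butyldimethylsilyloxy)labd-8(17)-en-19-oic acid | C=C1CC[C@@H]2[C@](C)(CCC[C@]2(C)C(=O)O)[C@H]1CC[C@H](C)CCO[Si](C)(C)C(C)(C)C | intermediate
18 | imbricatolic acid, (13S)-15-hydroxylabd-8(17)-en-19-oic acid | C=C1CC[C@@H]2[C@](C)(CCC[C@]2(C)C(=O)O)[C@H]1CC[C@H](C)CCO | intermediate
19 | (13S)-15-acetoxylabd-8(17)-en-19-oic acid | C=C1CC[C@@H]2[C@](C)(CCC[C@]2(C)C(=O)O)[C@H]1CC[C@H](C)CCOC(C)=O | target

**Step count**
Total: 17 steps. Longest linear sequence: 12 steps (steps 1–5 and 11–17, from podocarpic acid).

**Steps most likely to fail**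

1. Step 14. The C11 alkylpalladium may lose a β-hydrogen toward C12 before the silane delivers hydride. The alkyne may be reduced or hydrosilylated before it cyclises. Closure may also occur on both alkene faces, eroding the C9 configuration. The fallback sets out from 15 and returns at 16, replacing the palladium hydride by a tin-radical chain. With Bu3SnH added slowly and catalytic AIBN in benzene at 80 °C, the stannyl radical adds to terminal C17. The resulting C8 vinyl radical closes ring B 6-exo-trig onto C9, and the C11 radical is reduced by the tin hydride, giving the exocyclic vinylstannane F1. A carbon radical has no β-hydride elimination pathway. Brief protodestannylation of the vinylstannane F1 (TFA, CH2Cl2, 0 °C) then gives 16.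

2. Step 11. Addition of the metalated tetrazolyl sulfone to the neopentyl, α-quaternary C9 aldehyde may be slow. That would give time for self-condensation of the sulfone anion and attack on the C8 ester, and E selectivity may erode. The fallback sets out from 10 and 6 and returns at 13 by a stepwise Julia–Lythgoe olefination. Alcohol 10 is converted with PhSSPh and n-Bu3P into the phenyl sulfide F2, which is oxidised (molybdate, H2O2) to the phenyl sulfone F3. Its lithio derivative (n-BuLi, THF, −78 °C) is stable to self-condensation and adds to 6. The alkoxide is trapped with Ac2O to give the β-acetoxy sulfone F4 as a diastereomer mixture. Sodium amalgam (Na2HPO4, MeOH–THF, −20 °C) then eliminates reductively to the E alkene 13, whatever the adduct stereochemistry.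

3. Step 2. The partly cleaved, electron-poor ring fragments may take up ozone only slowly, so that degradation stalls while the benzylic C7 position begins to oxidise. The fallback sets out from 1 and returns at 3, dearomatising ring C before ozone is applied. Carboxyl-selective alkylation of 1 (MeI, KHCO3, DMF) gives methyl podocarpate F5 with the phenol free. IBX in DMF (or Fremy's salt) oxidises the phenol to the ortho-quinone F6, methyl 12,13-dioxopodocarpa-8(14),9(11)-dien-19-oate. Ozone then cleaves the two remaining C=C bonds to the ring-B 8,9-dione F7. The performic acid work-up splits this 1,2-dione to the diacid 3.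

**Further compounds**
F1 | step 14 | methyl (13S)-15-(tert-butyldimethylsilyloxy)-17-(tributylstannyl)labd-8(17)-en-19-oate (E/Z mixture) | CCCC[Sn](CCCC)(CCCC)C=C1CC[C@@H]2[C@](C)(CCC[C@]2(C)C(=O)OC)[C@H]1CC[C@H](C)CCO[Si](C)(C)C(C)(C)C
F2 | step 11 | tert-butyldimethyl{[(3R)-3-methyl-5-(phenylsulfanyl)pentyl]oxy}silane | c1ccccc1SCC[C@H](C)CCO[Si](C)(C)C(C)(C)C
F3 | step 11 | tert-butyldimethyl{[(3R)-3-methyl-5-(phenylsulfonyl)pentyl]oxy}silane | O=S(=O)(CC[C@H](C)CCO[Si](C)(C)C(C)(C)C)c1ccccc1
F4 | step 11 | β-acetoxy sulfone from 6 and F3 (C9 acetate, C11 phenylsulfonyl, diastereomer mixture) | COC(=O)CC[C@@H]1[C@](C)(CCC[C@]1(C)C(=O)OC)C(OC(C)=O)C(C[C@H](C)CCO[Si](C)(C)C(C)(C)C)S(=O)(=O)c1ccccc1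
F5 | step 2 | methyl podocarpate (methyl 12-hydroxypodocarpa-8,11,13-trien-19-oate) | Oc1ccc2CC[C@@H]3[C@](C)(CCC[C@]3(C)C(=O)OC)c2c1
F6 | step 2 | methyl 12,13-dioxopodocarpa-8(14),9(11)-dien-19-oate (ortho-quinone) | O=C1C(=O)C=C2CC[C@@H]3[C@](C)(CCC[C@]3(C)C(=O)OC)C2=C1
F7 | step 2 | methyl 8,9-dioxo-11,12,13,14-tetranorpodocarpan-19-oate (ring-B 1,2-dione) | O=C1CC[C@@H]2[C@](C)(CCC[C@]2(C)C(=O)OC)C1=O
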